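**Retrosynthetic overview**

1. (+)-Neoolivil is a C2-symmetric, all-trans oxolane (locants: O1; C2 and C5 aryl-bearing; C3 and C4 CH2OH-bearing). Both halves come from one C6–C3 aldehyde, O-pivaloyl coniferaldehyde 2.
2. Enabling feature: each aryl carbinol carbon (C2, C5) sits next to a ring carbon (C3, C4) that carries one exocyclic carbon. Read as vinyl on C4, the O1–C5–C4 unit is a 2-aryl-3-vinyloxirane (6), which Pd(0) opens with release of ring strain to an O–C–C dipole. Read as formyl on C3, the C2–C3 unit is the enal 2.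
3. Key disconnection: O1–C2 and C3–C4 together, a formal [3+2] of 6 with 2 under combined Pd(0)/secondary-amine catalysis. It builds the oxolane ring and sets three stereocentres (C2, C3, C4) next to the one carried in (C5).
4. Ring order: oxirane (step 3, temporary; Sharpless epoxidation sets C5), then oxolane (step 6); the aryl rings are bought. Endgame: vinyl to CHO, double reduction, ester removal.

Key step: step 6

Remark: catalyst-bound species of the catalytic cycles (π-allylpalladium, iminium, enamine) are transient, are described in the Why lines and are not numbered.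

**Step 1**
Reactants: 1 (E)-coniferaldehyde
Product: 2 2-methoxy-4-[(E)-3-oxoprop-1-en-1-yl]phenyl pivalate
Conditions: PivCl, Et3N, DMAP (cat.), CH2Cl2, 0 °C → rt
Reagents that add atoms: pivaloyl chloride, CC(C)(C)C(=O)Cl
Why: DMAP-catalysed O-acylation of the only hydroxyl group; the pivalate makes the guaiacyl ring electron-neutral (taming the later benzylic oxirane) and is hindered enough for the amine, ylide and hydride steps.

**Step 2**
Reactants: 2 2-methoxy-4-[(E)-3-oxoprop-1-en-1-yl]phenyl pivalate
Product: 3 4-[(E)-3-hydroxyprop-1-en-1-yl]-2-methoxyphenyl pivalate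
Conditions: NaBH4, CeCl3·7H2O, MeOH, −20 °C
Reagents that add atoms: none
Why: Luche reduction should deliver hydride 1,2 to the enal and leave the alkene and the aryl ester untouched.

**Step 3**
Reactants: 3 4-[(E)-3-hydroxyprop-1-en-1-yl]-2-methoxyphenyl pivalate
Product: 4 4-[(2S,3S)-3-(hydroxymethyl)oxiran-2-yl]-2-methoxyphenyl pivalate
Conditions: Ti(OiPr)4 (10 mol%), L-(+)-DIPT (12 mol%), t-BuOOH, 4 Å MS, CH2Cl2, −20 °C; non-basic work-up
Reagents that add atoms: tert-butyl hydroperoxide, CC(C)(C)OO
Why: Katsuki–Sharpless asymmetric epoxidation of an (E)-cinnamyl alcohol; the L-(+)-tartrate complex should deliver oxygen to the face that gives the (2S,3S)-trans-oxirane, which fixes the future C5.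

**Step 4**
Reactants: 4 4-[(2S,3S)-3-(hydroxymethyl)oxiran-2-yl]-2-methoxyphenyl pivalate
Product: 5 4-[(2S,3R)-3-formyloxiran-2-yl]-2-methoxyphenyl pivalate
Conditions: PhI(OAc)2, TEMPO (10 mol%), CH2Cl2, rt
Reagents that add atoms: none
Why: Oxoammonium (TEMPO) oxidation of the primary alcohol should stop at the aldehyde without opening the oxirane or epimerising the α-centre (the descriptor changes by priority only).

**Step 5**
Reactants: 5 4-[(2S,3R)-3-formyloxiran-2-yl]-2-methoxyphenyl pivalate
Product: 6 4-[(2S,3S)-3-ethenyloxiran-2-yl]-2-methoxyphenyl pivalate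
Conditions: Ph3PCH3Br, KHMDS, THF, −78 → 0 °C
Reagents that add atoms: methyltriphenylphosphonium bromide, C[P+](c1ccccc1)(c1ccccc1)c1ccccc1.[Br-]
Why: Wittig methylenation with the non-stabilised ylide at low temperature should convert the formyl group far faster than the ylide attacks the hindered aryl ester or the oxirane.

**Step 6**
Reactants: 6 4-[(2S,3S)-3-ethenyloxiran-2-yl]-2-methoxyphenyl pivalate and 2 2-methoxy-4-[(E)-3-oxoprop-1-en-1-yl]phenyl pivalate
Product: 7 (2R,3R,4R,5R)-4-ethenyl-2,5-bis[3-methoxy-4-(pivaloyloxy)phenyl]oxolane-3-carbaldehyde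
Conditions: Pd(PPh3)4 (5 mol%), (R)-α,α-diphenylprolinol trimethylsilyl ether (20 mol%), PhCO2H (20 mol%), 2 (1.5 equiv), THF, 0 °C → rt, slow addition of 6
Reagents that add atoms: none
Why: Proposed new method: Pd(0) ionises the strained oxirane of 6 at its allylic C–O bond (future C4, anti) to a zwitterionic π-allylpalladium alkoxide, whose oxygen adds to C-β of the iminium ion formed from 2 and the amine (O1–C2), and the resulting enamine attacks the internal allyl carbon anti to Pd (C3–C4) before hydrolysis releases 7 and both catalysts. The closest known reaction types are the Pd(0)-catalysed formal [3+2] cycloaddition of vinyl oxiranes with doubly activated alkenes and the amine/Pd co-catalysed annulations of enals (formal [3+2] with vinylcyclopropanes, oxa-Michael/carbocyclisation with propargylic alcohols); not yet shown is a vinyl oxirane as the O–C–C partner of an iminium-activated enal. The oxolane is closed in the C–C bond-forming event, a 5-exo-trig attack of the enamine carbon on the internal allyl terminus (five-membered ring instead of the seven-membered ring from terminal attack), after an intermolecular, reversible C–O bond formation. C5 comes unchanged from 6; C2 is set by the catalyst, whose diphenyl(silyloxy)methyl group shields the Si face of C-β so that oxygen adds to the Re face (2R, hence 2,5-trans); C4 forms with net retention (two inversions), which places vinyl trans to the C5 aryl and is also the less hindered outcome if π–σ–π exchange intervenes; C3 is set by allylation of the enamine anti to the C2 aryl group and stays epimerisable α to CHO, the all-trans isomer being the thermodynamic minimum. The step needs ionisation of the allylic and not the benzylic C–O bond (secured by the vinyl group and the electron-neutral pivaloyloxyaryl ring), C- instead of O-allylation (O-allylation and acetal formation at the formyl group give allylic ethers that Pd(0) re-ionises, whereas the C–C closure is irreversible), and capture of the zwitterion before it isomerises to a ketone (excess 2, slow addition of 6).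

**Step 7**
Reactants: 7 (2R,3R,4R,5R)-4-ethenyl-2,5-bis[3-methoxy-4-(pivaloyloxy)phenyl]oxolane-3-carbaldehyde
Product: 10 (2R,3S,4S,5R)-3,4-bis(hydroxymethyl)-2,5-bis[3-methoxy-4-(pivaloyloxy)phenyl]oxolane, via 4-(1,2-dihydroxyethyl) analogue of 7 (epimers at the new carbinol carbon) 8 (not isolated), via (2R,3R,4R,5R)-2,5-bis[3-methoxy-4-(pivaloyloxy)phenyl]oxolane-3,4-dicarbaldehyde 9 (not isolated)
Conditions: OsO4 (2 mol%), NaIO4, 2,6-lutidine, dioxane/H2O, rt; extractive work-up; then NaBH4, MeOH, 0 °C
Reagents that add atoms: osmium tetroxide, O=[Os](=O)(=O)=O; sodium periodate, [Na+].[O-]I(=O)(=O)=O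
Why: Lemieux–Johnson cleavage of the only alkene followed by borohydride reduction of both formyl groups; both α-centres are already all-trans (thermodynamic) and E1cB opening of the ring would be a retro-5-endo-trig process, so the stereocentres should survive.

**Step 8**
Reactants: 10 (2R,3S,4S,5R)-3,4-bis(hydroxymethyl)-2,5-bis[3-methoxy-4-(pivaloyloxy)phenyl]oxolane
Product: 11 (+)-neoolivil, [(2R,3S,4S,5R)-2,5-bis(4-hydroxy-3-methoxyphenyl)oxolane-3,4-diyl]dimethanol
Conditions: K2CO3 (cat.), MeOH, rt; aq. NH4Cl
Reagents that add atoms: none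
Why: Base-catalysed transesterification (methanolysis) of the two aryl pivalates should release the phenols under conditions that touch no stereocentre.

**Compound list**

1 | (E)-coniferaldehyde, (E)-3-(4-hydroxy-3-methoxyphenyl)prop-2-enal | COc1cc(/C=C/C=O)ccc1O | starting material
2 | 2-methoxy-4-[(E)-3-oxoprop-1-en-1-yl]phenyl pivalate | COc1cc(/C=C/C=O)ccc1OC(=O)C(C)(C)C | intermediate
3 | 4-[(E)-3-hydroxyprop-1-en-1-yl]-2-methoxyphenyl pivalate | COc1cc(/C=C/CO)ccc1OC(=O)C(C)(C)C | intermediate
4 | 4-[(2S,3S)-3-(hydroxymethyl)oxiran-2-yl]-2-methoxyphenyl pivalate | COc1cc([C@@H]2O[C@H]2CO)ccc1OC(=O)C(C)(C)C | intermediate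
5 | 4-[(2S,3R)-3-formyloxiran-2-yl]-2-methoxyphenyl pivalate | COc1cc([C@@H]2O[C@H]2C=O)ccc1OC(=O)C(C)(C)C | intermediate
6 | 4-[(2S,3S)-3-ethenyloxiran-2-yl]-2-methoxyphenyl pivalate | COc1cc([C@@H]2O[C@H]2C=C)ccc1OC(=O)C(C)(C)C | intermediate
7 | (2R,3R,4R,5R)-4-ethenyl-2,5-bis[3-methoxy-4-(pivaloyloxy)phenyl]oxolane-3-carbaldehyde | COc1cc([C@@H]2O[C@@H](c3ccc(OC(=O)C(C)(C)C)c(OC)c3)[C@H](C=C)[C@H]2C=O)ccc1OC(=O)C(C)(C)C | intermediate
8 | 4-(1,2-dihydroxyethyl) analogue of 7 (epimers at the new carbinol carbon) | COc1cc([C@@H]2O[C@@H](c3ccc(OC(=O)C(C)(C)C)c(OC)c3)[C@H](C(O)CO)[C@H]2C=O)ccc1OC(=O)C(C)(C)C | intermediate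
9 | (2R,3R,4R,5R)-2,5-bis[3-methoxy-4-(pivaloyloxy)phenyl]oxolane-3,4-dicarbaldehyde | COc1cc([C@@H]2O[C@@H](c3ccc(OC(=O)C(C)(C)C)c(OC)c3)[C@H](C=O)[C@H]2C=O)ccc1OC(=O)C(C)(C)C | intermediate
10 | (2R,3S,4S,5R)-3,4-bis(hydroxymethyl)-2,5-bis[3-methoxy-4-(pivaloyloxy)phenyl]oxolane | COc1cc([C@@H]2O[C@@H](c3ccc(OC(=O)C(C)(C)C)c(OC)c3)[C@H](CO)[C@H]2CO)ccc1OC(=O)C(C)(C)C | intermediate
11 | (+)-neoolivil | COc1cc([C@@H]2O[C@@H](c3ccc(O)c(OC)c3)[C@H](CO)[C@H]2CO)ccc1O | target

**Totals**

Total step count: 8. Longest linear sequence: 8 steps (1 → 11; compound 2 is used again in step 6).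

**Steps most likely to fail**

1. Step 6 (proposed new method). The zwitterionic π-allylpalladium alkoxide may isomerise to an allyl aryl ketone or dienol faster than it is captured by the iminium ion. The amine catalyst may be consumed by N-allylation, and facial control at C3/C4 may be incomplete. Fallback with known chemistry, setting out from 6 and returning at 11: commercial vanillin would be pivaloylated to 4-formyl-2-methoxyphenyl pivalate F1 and condensed with dimethyl malonate (Knoevenagel, piperidine/AcOH) to the arylidene malonate F2. The established Pd(0)-catalysed formal [3+2] cycloaddition of a vinyl oxirane with a doubly activated alkene (6 + F2, Pd(PPh3)4, THF) should give the oxolane-3,3-diester F3, from which the 2,5-trans-4,5-trans isomer would be separated. Krapcho dealkoxycarbonylation (LiCl, wet DMSO, heat) should give the monoester F4, with C3 set trans under thermodynamic control. Lemieux–Johnson cleavage of the vinyl group should give the aldehyde ester F5, and LiAlH4 should reduce ester and aldehyde and cleave both pivalates to give 11.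

2. Step 5. The basic ylide may epimerise or open the α-formyl oxirane, or be acylated by the aryl pivalate. Fallback that installs the alkene before the oxirane, setting out from 2 and returning at 6: Wittig methylenation of the robust enal 2 should give 4-[(1E)-buta-1,3-dien-1-yl]-2-methoxyphenyl pivalate F6. Shi epoxidation with the L-fructose-derived ketone (Oxone, buffered MeCN/dimethoxymethane/H2O, 0 °C) should epoxidise the trans-disubstituted styrenyl alkene selectively and give 6 as the (S,S)-oxirane. This bypasses compounds 3–5.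

3. Step 7. The dialdehyde may epimerise or eliminate under the buffered oxidative conditions, or the electron-rich parts of the molecule may be over-oxidised during the long osmium/periodate exposure. Fallback that removes the sensitive formyl group first, setting out from 7 and returning at 10: NaBH4 reduction of 7 should give [(2R,3S,4R,5R)-4-ethenyl-2,5-bis[3-methoxy-4-(pivaloyloxy)phenyl]oxolan-3-yl]methanol F7. Ozonolysis (O3, CH2Cl2/MeOH, −78 °C) with NaBH4 work-up should then convert the vinyl group directly into the second hydroxymethyl group and give 10.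

**Further compounds**

F1 | step 6 | 4-formyl-2-methoxyphenyl pivalate | COc1cc(C=O)ccc1OC(=O)C(C)(C)C
F2 | step 6 | dimethyl 2-{[3-methoxy-4-(pivaloyloxy)phenyl]methylidene}propanedioate | COC(=O)C(=Cc1ccc(OC(=O)C(C)(C)C)c(OC)c1)C(=O)OC
F3 | step 6 | dimethyl (2S,4R,5R)-4-ethenyl-2,5-bis[3-methoxy-4-(pivaloyloxy)phenyl]oxolane-3,3-dicarboxylate | COc1cc([C@@H]2O[C@@H](c3ccc(OC(=O)C(C)(C)C)c(OC)c3)[C@H](C=C)C2(C(=O)OC)C(=O)OC)ccc1OC(=O)C(C)(C)C
F4 | step 6 | methyl (2R,3R,4R,5R)-4-ethenyl-2,5-bis[3-methoxy-4-(pivaloyloxy)phenyl]oxolane-3-carboxylate | COc1cc([C@@H]2O[C@@H](c3ccc(OC(=O)C(C)(C)C)c(OC)c3)[C@H](C=C)[C@H]2C(=O)OC)ccc1OC(=O)C(C)(C)C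
F5 | step 6 | methyl (2R,3R,4R,5R)-4-formyl-2,5-bis[3-methoxy-4-(pivaloyloxy)phenyl]oxolane-3-carboxylate | COc1cc([C@@H]2O[C@@H](c3ccc(OC(=O)C(C)(C)C)c(OC)c3)[C@H](C=O)[C@H]2C(=O)OC)ccc1OC(=O)C(C)(C)C
F6 | step 5 | 4-[(1E)-buta-1,3-dien-1-yl]-2-methoxyphenyl pivalate | COc1cc(/C=C/C=C)ccc1OC(=O)C(C)(C)C
F7 | step 7 | [(2R,3S,4R,5R)-4-ethenyl-2,5-bis[3-methoxy-4-(pivaloyloxy)phenyl]oxolan-3-yl]methanol | COc1cc([C@@H]2O[C@@H](c3ccc(OC(=O)C(C)(C)C)c(OC)c3)[C@H](C=C)[C@H]2CO)ccc1OC(=O)C(C)(C)C
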